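**Assumptions:** The target has no stereocentres or double-bond geometry (it is achiral), so the "single enantiomer" requirement imposes nothing. The acyl chain is read as C30 (triacontanoyl, 29 alkyl carbons plus the carbonyl carbon).

## Retrosynthetic overview

1. The obvious acyl C–O disconnection (triacontanoic acid + tyrosol) is avoided; the ester is cut at the alkyl O–CH2 bond instead.
2. The target comes from a (Z)-enol ester by one hydrogenation that saturates the styryl C=C and removes an O-benzyl group.
3. The enol ester comes from Ru-catalysed anti-Markovnikov addition of the free C30 acid O–H across a terminal aryl alkyne (Ru-vinylidene pathway). No acid activation is needed and no phenol/alcohol selectivity problem arises.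
4. No rings are formed; the benzene ring is bought as 1-(benzyloxy)-4-ethynylbenzene.

## Route

**Step 1**

Reactants: **1** triacontanoic acid (melissic acid, 1.0 equiv); **2** 1-(benzyloxy)-4-ethynylbenzene (1.3 equiv)

Product: **3** (Z)-2-[4-(benzyloxy)phenyl]ethenyl triacontanoate

Conditions: Ru(η3-2-methylallyl)2(dppb) 2 mol% (pre-formed from Ru(cod)(methallyl)2 + dppb), toluene (0.1 M), 65–70 °C, Ar, 16 h; short plug of Et3N-deactivated silica (no alcohols in work-up)

Reagents that add atoms: none (both partners are numbered compounds; 100% atom-economic addition)

Why: Ru-catalysed anti-Markovnikov hydro-oxycarbonylation of a terminal alkyne. The alkyne isomerises to a Ru-vinylidene and the carboxylate attacks the electrophilic Cα, giving the linear (Z)-enol ester. The benzyl ether is inert, and the alkene geometry is irrelevant because step 2 removes it.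

**Step 2**

Reactants: **3** (Z)-2-[4-(benzyloxy)phenyl]ethenyl triacontanoate

Product: **4** 2-(4-hydroxyphenyl)ethyl triacontanoate (Basalethanolide B)

Conditions: H2 (1 atm), 10% Pd/C (10 wt%), THF/EtOAc 1:1, 40 °C, 8–12 h; hot filtration through Celite; recrystallise from acetone

Reagents that add atoms: none (only hydrogen is added; the benzyl group leaves as toluene)

Why: Heterogeneous catalytic hydrogenation saturates the styryl enol-ester C=C, and the same catalyst hydrogenolyses the benzylic aryl ether. The new ester O–CH2 bond is homobenzylic and is not cleaved. The aprotic solvent prevents transesterification of the enol ester, and no stereocentre is created.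

## Compound list

1 | triacontanoic acid | CCCCCCCCCCCCCCCCCCCCCCCCCCCCCC(=O)O | starting material

2 | 1-(benzyloxy)-4-ethynylbenzene | C#Cc1ccc(OCc2ccccc2)cc1 | starting material

3 | (Z)-2-[4-(benzyloxy)phenyl]ethenyl triacontanoate | CCCCCCCCCCCCCCCCCCCCCCCCCCCCCC(=O)O/C=C\c1ccc(OCc2ccccc2)cc1 | intermediate

4 | 2-(4-hydroxyphenyl)ethyl triacontanoate (Basalethanolide B) | CCCCCCCCCCCCCCCCCCCCCCCCCCCCCC(=O)OCCc1ccc(O)cc1 | target

## Summary

Total step count: 2

Longest linear sequence: 2

Steps most likely to fail (the route has only two steps, so both are listed, plus a second distinct failure mode of step 2):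

1. **Step 1, low conversion or wrong regiochemistry.** The waxy C30 acid is poorly soluble at 65 °C, the aryl alkyne can dimerise to enynes, and some Markovnikov gem-enol ester may form. Fallback: keep the O–alkyl disconnection but switch to SN2 carboxylate alkylation. Treat the caesium salt of **1** (Cs2CO3, DMF/THF, 60 °C) with 1-(benzyloxy)-4-(2-bromoethyl)benzene, then debenzylate with H2, Pd/C.

2. **Step 2, hydrogenolysis of the vinylic C–O bond.** The enol ester could be cleaved before the C=C is saturated, returning acid **1** and a 4-ethylphenol derivative. Fallback: avoid the enol ester altogether. Use acridinium photoredox anti-Markovnikov hydroacyloxylation of 4-(benzyloxy)styrene with **1** (Mes-Acr+ catalyst, thiol H-atom donor, blue LED) to form the saturated ester directly, then debenzylate separately.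

3. **Step 2, incomplete O-debenzylation.** The waxy product may coat the catalyst and stall the hydrogenolysis. Fallback: change the protecting-group logic. Run step 1 with tert-butyl(4-ethynylphenoxy)dimethylsilane, hydrogenate only the C=C (Pd/C or Rh), and free the phenol with buffered fluoride (TBAF/AcOH or HF·pyridine, THF), which leaves the alkyl ester intact.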